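**Plan**

- Retrosynthesis: the ring B phenol is masked as a benzyl ether and the C1 methoxy group of ring A is traced back to an acetyl group (Baeyer–Villiger). Ring A, at its dihydro level, is then cut at C5–C6 and C1–C2 by a retro-[4+2] into pent-3-yn-2-one and a 2-aryloxy-3-isopropylbuta-1,3-diene.
- Enabling feature: in ring A the ether carbon C4 lies para to the methoxy carbon C1, with the isopropyl carbon C3 next to C4 and the methyl carbon C6 next to C1. This is the 1,4-adduct pattern of a 2-oxygenated diene with a β-methyl ynone.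
- The CH2 on the oxygen-bearing diene carbon is cut next (ester methylenation), then the ester C–O bond, giving the ring B phenol and 2-isopropylacrylic acid. The crowded diaryl ether bond is therefore never made by an aryl coupling.
- Forward: ring B comes from thymol (para-methoxylation, ortho-formylation, benzylation, Baeyer–Villiger of the aldehyde) and the acid from diethyl isopropylmalonate. Esterification and methylenation give the diene; ring A is built last by cycloaddition, dehydrogenation and acetyl-to-methoxy exchange.
- Stereochemistry: the target and all intermediates of the main route are free of stereocentres, so only regiochemistry has to be controlled.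

Key step: step 10

Remark: thymol, benzyl bromide, diethyl isopropylmalonate and pent-3-yn-2-one are taken as commercial.

**Route**

Step 1
Reactants: 1 thymol (2-isopropyl-5-methylphenol)
Product: 2 4-bromo-2-isopropyl-5-methylphenol
Conditions: NBS (1.0 equiv), MeCN, 0 °C → rt
Reagents that add atoms: N-bromosuccinimide, O=C1CCC(=O)N1Br
Why: Electrophilic aromatic bromination of a phenol goes para to the hydroxyl group, the only free ortho site being the more crowded one between OH and the ring methyl group.

Step 2
Reactants: 2 4-bromo-2-isopropyl-5-methylphenol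
Product: 3 2-isopropyl-4-methoxy-5-methylphenol
Conditions: NaOMe (5 equiv), CuI (10 mol %), MeOH–DMF, 110 °C; then aq. HCl
Reagents that add atoms: sodium methoxide, [Na+].[O-]C
Why: Ullmann-type copper-catalysed methoxylation of an aryl bromide by NaOMe is established for bromophenols, whose phenoxide form does not interfere.

Step 3
Reactants: 3 2-isopropyl-4-methoxy-5-methylphenol
Product: 4 2-hydroxy-3-isopropyl-5-methoxy-6-methylbenzaldehyde
Conditions: MgCl2, Et3N, (CH2O)n, MeCN, reflux; then aq. HCl
Reagents that add atoms: paraformaldehyde (as formaldehyde), C=O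
Why: In the magnesium-mediated ortho-formylation of phenols the magnesium phenoxide directs formaldehyde to the single free ortho position, and a second formaldehyde takes up hydride to give the salicylaldehyde.

Step 4
Reactants: 4 2-hydroxy-3-isopropyl-5-methoxy-6-methylbenzaldehyde; 5 benzyl bromide
Product: 6 2-(benzyloxy)-3-isopropyl-5-methoxy-6-methylbenzaldehyde
Conditions: K2CO3, DMF, 60 °C
Reagents that add atoms: none
Why: Williamson ether synthesis (SN2 of the phenoxide on benzyl bromide) caps the oxygen next to the isopropyl group, the one that must end as the free phenol of the target.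

Step 5
Reactants: 6 2-(benzyloxy)-3-isopropyl-5-methoxy-6-methylbenzaldehyde
Product: 8 2-(benzyloxy)-3-isopropyl-5-methoxy-6-methylphenol, via aryl formate 7 (not isolated)
Conditions: m-CPBA, CH2Cl2, 0 °C → rt; then K2CO3 (cat.), MeOH, rt
Reagents that add atoms: m-chloroperbenzoic acid, O=C(OO)c1cccc(Cl)c1
Why: Baeyer–Villiger (Dakin-type) oxidation of an electron-rich benzaldehyde proceeds with aryl migration to the aryl formate, which base-catalysed methanolysis converts into the phenol.

Step 6
Reactants: 9 diethyl isopropylmalonate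
Product: 10 isopropylmalonic acid
Conditions: KOH, EtOH–H2O, reflux; then aq. HCl
Reagents that add atoms: potassium hydroxide, [K+].[OH-]
Why: Saponification of both ester groups by acyl–oxygen cleavage with hydroxide, then acidification, gives the malonic acid.

Step 7
Reactants: 10 isopropylmalonic acid
Product: 11 2-isopropylacrylic acid (3-methyl-2-methylidenebutanoic acid)
Conditions: (CH2O)n, Et2NH, EtOAc, reflux
Reagents that add atoms: paraformaldehyde (as formaldehyde), C=O
Why: Mannich-type condensation of a monosubstituted malonic acid with formaldehyde and a secondary amine, followed by decarboxylative elimination, is the standard route to 2-alkylacrylic acids.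

Step 8
Reactants: 11 2-isopropylacrylic acid; 8 2-(benzyloxy)-3-isopropyl-5-methoxy-6-methylphenol
Product: 13 2-(benzyloxy)-3-isopropyl-5-methoxy-6-methylphenyl 3-methyl-2-methylidenebutanoate, via 2-isopropylacryloyl chloride 12 (not isolated)
Conditions: (COCl)2, DMF (cat.), CH2Cl2, 0 °C → rt; then 8, Et3N, DMAP (cat.), CH2Cl2, 0 °C → rt
Reagents that add atoms: none
Why: Acid chloride formation followed by DMAP-catalysed acylation is the reliable esterification for a 2,6-disubstituted phenol, and the acryloyl unit has no α-hydrogen from which a ketene could form.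

Step 9
Reactants: 13 2-(benzyloxy)-3-isopropyl-5-methoxy-6-methylphenyl 3-methyl-2-methylidenebutanoate
Product: 14 2-[2-(benzyloxy)-3-isopropyl-5-methoxy-6-methylphenoxy]-3-isopropylbuta-1,3-diene
Conditions: Cp2TiMe2 (2.5 equiv), toluene, 70 °C, dark
Reagents that add atoms: dimethyltitanocene Cp2TiMe2, C[Ti](C)(C1C=CC=C1)C1C=CC=C1
Why: In the Petasis methylenation Cp2TiMe2 loses methane to give Cp2Ti=CH2, which converts the ester carbonyl into the enol ether by [2+2] addition and cycloreversion; this is known for aryl esters and for acrylate esters (giving 2-oxygenated 1,3-dienes), and it leaves the conjugated C=C bond untouched.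

Step 10
Reactants: 14 2-[2-(benzyloxy)-3-isopropyl-5-methoxy-6-methylphenoxy]-3-isopropylbuta-1,3-diene; 15 pent-3-yn-2-one
Product: 16 1-{4-[2-(benzyloxy)-3-isopropyl-5-methoxy-6-methylphenoxy]-5-isopropyl-2-methylcyclohexa-1,4-dien-1-yl}ethanone
Conditions: 15 (5 equiv), BHT (cat.), toluene, sealed tube, 130 °C
Reagents that add atoms: none
Why: A concerted, thermally allowed [4+2] cycloaddition of normal electron demand joins the HOMO of the oxygen-substituted diene to the LUMO of the ynone and forms C5–C6 and C1–C2 of ring A in one event. The closest known reaction type is the Diels–Alder reaction of 2-alkoxy- and 2-silyloxybuta-1,3-dienes with acetylenic ketones, which gives cyclohexa-1,4-dienes that are later dehydrogenated to arenes. Ring A closes by intermolecular [4+2] annulation, the two diene termini bonding suprafacially across the alkyne to give a six-membered carbocycle with an enol ether and an enone double bond. No stereocentre arises, because the only sp3 atoms of the new ring are two CH2 groups. The step needs regioselectivity: the CH2 terminus on the aryloxy-bearing carbon has the largest HOMO coefficient and should bond to the methyl-bearing β-carbon of the ynone, placing acetyl para to aryloxy, while the 3-isopropyl group is only a weak alkyl donor pulling the other way. The 2,6-disubstituted aryl ring should twist out of the diene plane and leave both faces open, and excess ynone with a radical inhibitor should hold back diene polymerisation.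

Step 11
Reactants: 16 1-{4-[2-(benzyloxy)-3-isopropyl-5-methoxy-6-methylphenoxy]-5-isopropyl-2-methylcyclohexa-1,4-dien-1-yl}ethanone
Product: 17 1-{4-[2-(benzyloxy)-3-isopropyl-5-methoxy-6-methylphenoxy]-5-isopropyl-2-methylphenyl}ethanone
Conditions: DDQ (1.1 equiv), toluene, rt
Reagents that add atoms: none
Why: Dehydrogenation of a cyclohexa-1,4-diene by DDQ (hydride abstraction from a doubly allylic CH2, then proton loss) is fast at room temperature and driven by aromatisation, and a benzyl aryl ether is inert under these conditions.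

Step 12
Reactants: 17 1-{4-[2-(benzyloxy)-3-isopropyl-5-methoxy-6-methylphenoxy]-5-isopropyl-2-methylphenyl}ethanone
Product: 19 4-[2-(benzyloxy)-3-isopropyl-5-methoxy-6-methylphenoxy]-5-isopropyl-2-methylphenol, via aryl acetate 18 (not isolated)
Conditions: m-CPBA, CF3CO2H (cat.), CH2Cl2, 0 °C → rt; then K2CO3 (cat.), MeOH, rt
Reagents that add atoms: m-chloroperbenzoic acid, O=C(OO)c1cccc(Cl)c1
Why: In the Baeyer–Villiger oxidation of an aryl methyl ketone the aryl group, made electron-rich by the para aryloxy oxygen and twisted by the ortho methyl group, migrates in preference to methyl; the resulting aryl acetate is cleaved by base-catalysed methanolysis.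

Step 13
Reactants: 19 4-[2-(benzyloxy)-3-isopropyl-5-methoxy-6-methylphenoxy]-5-isopropyl-2-methylphenol
Product: 20 2-(benzyloxy)-1-isopropyl-3-(2-isopropyl-4-methoxy-5-methylphenoxy)-5-methoxy-4-methylbenzene
Conditions: MeI, K2CO3, acetone, reflux
Reagents that add atoms: iodomethane, CI
Why: Williamson methylation (SN2) of the only free phenol installs the C1 methoxy group of ring A.

Step 14
Reactants: 20 2-(benzyloxy)-1-isopropyl-3-(2-isopropyl-4-methoxy-5-methylphenoxy)-5-methoxy-4-methylbenzene
Product: 21 2-isopropyl-6-(2-isopropyl-4-methoxy-5-methylphenoxy)-4-methoxy-5-methylphenol (target)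
Conditions: H2 (1 atm), 10% Pd/C, EtOAc–EtOH, rt
Reagents that add atoms: none
Why: Catalytic hydrogenolysis on Pd/C cleaves the benzylic C–O bond of the benzyl aryl ether, while the methyl ethers, the diaryl ether and both arenes are untouched.

**Compound list**

1 | thymol (2-isopropyl-5-methylphenol) | Cc1ccc(C(C)C)c(O)c1 | starting material
2 | 4-bromo-2-isopropyl-5-methylphenol | Cc1cc(O)c(C(C)C)cc1Br | intermediate
3 | 2-isopropyl-4-methoxy-5-methylphenol | COc1cc(C(C)C)c(O)cc1C | intermediate
4 | 2-hydroxy-3-isopropyl-5-methoxy-6-methylbenzaldehyde | COc1cc(C(C)C)c(O)c(C=O)c1C | intermediate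
5 | benzyl bromide | BrCc1ccccc1 | starting material
6 | 2-(benzyloxy)-3-isopropyl-5-methoxy-6-methylbenzaldehyde | COc1cc(C(C)C)c(OCc2ccccc2)c(C=O)c1C | intermediate
7 | 2-(benzyloxy)-3-isopropyl-5-methoxy-6-methylphenyl formate | COc1cc(C(C)C)c(OCc2ccccc2)c(OC=O)c1C | intermediate
8 | 2-(benzyloxy)-3-isopropyl-5-methoxy-6-methylphenol | COc1cc(C(C)C)c(OCc2ccccc2)c(O)c1C | intermediate
9 | diethyl isopropylmalonate | CCOC(=O)C(C(C)C)C(=O)OCC | starting material
10 | isopropylmalonic acid | CC(C)C(C(=O)O)C(=O)O | intermediate
11 | 2-isopropylacrylic acid (3-methyl-2-methylidenebutanoic acid) | C=C(C(C)C)C(=O)O | intermediate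
12 | 2-isopropylacryloyl chloride (3-methyl-2-methylidenebutanoyl chloride) | C=C(C(C)C)C(Cl)=O | intermediate
13 | 2-(benzyloxy)-3-isopropyl-5-methoxy-6-methylphenyl 3-methyl-2-methylidenebutanoate | C=C(C(C)C)C(=O)Oc1c(C)c(OC)cc(C(C)C)c1OCc1ccccc1 | intermediate
14 | 2-[2-(benzyloxy)-3-isopropyl-5-methoxy-6-methylphenoxy]-3-isopropylbuta-1,3-diene | C=C(Oc1c(C)c(OC)cc(C(C)C)c1OCc1ccccc1)C(=C)C(C)C | intermediate
15 | pent-3-yn-2-one | CC#CC(C)=O | starting material
16 | 1-{4-[2-(benzyloxy)-3-isopropyl-5-methoxy-6-methylphenoxy]-5-isopropyl-2-methylcyclohexa-1,4-dien-1-yl}ethanone | CC(=O)C1=C(C)CC(Oc2c(C)c(OC)cc(C(C)C)c2OCc2ccccc2)=C(C(C)C)C1 | intermediate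
17 | 1-{4-[2-(benzyloxy)-3-isopropyl-5-methoxy-6-methylphenoxy]-5-isopropyl-2-methylphenyl}ethanone | CC(=O)c1cc(C(C)C)c(Oc2c(C)c(OC)cc(C(C)C)c2OCc2ccccc2)cc1C | intermediate
18 | 4-[2-(benzyloxy)-3-isopropyl-5-methoxy-6-methylphenoxy]-5-isopropyl-2-methylphenyl acetate | CC(=O)Oc1cc(C(C)C)c(Oc2c(C)c(OC)cc(C(C)C)c2OCc2ccccc2)cc1C | intermediate
19 | 4-[2-(benzyloxy)-3-isopropyl-5-methoxy-6-methylphenoxy]-5-isopropyl-2-methylphenol | Oc1cc(C(C)C)c(Oc2c(C)c(OC)cc(C(C)C)c2OCc2ccccc2)cc1C | intermediate
20 | 2-(benzyloxy)-1-isopropyl-3-(2-isopropyl-4-methoxy-5-methylphenoxy)-5-methoxy-4-methylbenzene | COc1cc(C(C)C)c(Oc2c(C)c(OC)cc(C(C)C)c2OCc2ccccc2)cc1C | intermediate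
21 | 2-isopropyl-6-(2-isopropyl-4-methoxy-5-methylphenoxy)-4-methoxy-5-methylphenol | COc1cc(C(C)C)c(Oc2c(C)c(OC)cc(C(C)C)c2O)cc1C | target

**Count**

Total steps: 14. Longest linear sequence: 12 steps (steps 1–5 and 8–14, from thymol 1 to 21); the acid branch (steps 6–7) joins at step 8.

**Steps most likely to fail**

Step 10. The cycloaddition of the internal ynone may be slow at a diene that is pushed out of planarity by its isopropyl and aryloxy groups. Thermal polymerisation or adventitious hydrolysis of the enol ether may then win, and the para regioselectivity may erode. The fallback keeps the cycloaddition but uses a far more reactive terminal ynone and brings in the C6 methyl group afterwards. From diene 14, but-3-yn-2-one (toluene, 60–80 °C) should give 1-{4-[2-(benzyloxy)-3-isopropyl-5-methoxy-6-methylphenoxy]-5-isopropylcyclohexa-1,4-dien-1-yl}ethanone F1. DDQ should dehydrogenate it to 1-{4-[2-(benzyloxy)-3-isopropyl-5-methoxy-6-methylphenoxy]-3-isopropylphenyl}ethanone F2. Baeyer–Villiger oxidation with m-CPBA should give 4-[2-(benzyloxy)-3-isopropyl-5-methoxy-6-methylphenoxy]-3-isopropylphenyl acetate F3, and methanolysis (K2CO3, MeOH) should give 4-[2-(benzyloxy)-3-isopropyl-5-methoxy-6-methylphenoxy]-3-isopropylphenol F4. Magnesium-mediated ortho-formylation (MgCl2, Et3N, paraformaldehyde) at the less hindered ortho position should give 5-[2-(benzyloxy)-3-isopropyl-5-methoxy-6-methylphenoxy]-2-hydroxy-4-isopropylbenzaldehyde F5. Methylation (MeI, K2CO3) should give 5-[2-(benzyloxy)-3-isopropyl-5-methoxy-6-methylphenoxy]-4-isopropyl-2-methoxybenzaldehyde F6. Hydrogenation over Pd/C in AcOH should then reduce the electron-rich formyl group to the methyl group and remove the benzyl group in one operation, so that the sequence comes back to the route at the target 21.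

Step 9. Methylenation of the hindered aryl ester may stay incomplete, the titanium adduct may collapse with expulsion of the aryloxide instead of olefination, and the aryloxydiene may hydrolyse or polymerise during isolation. The fallback builds the diene from the phenol without a titanium carbene. From phenol 8, Williamson alkylation with 1-bromo-3-methylbutan-2-one (K2CO3, acetone) should give 1-[2-(benzyloxy)-3-isopropyl-5-methoxy-6-methylphenoxy]-3-methylbutan-2-one F7. Regioselective Mannich α-methylenation at the aryloxy-bearing CH2 (paraformaldehyde, diisopropylammonium trifluoroacetate, THF, reflux) should give 2-[2-(benzyloxy)-3-isopropyl-5-methoxy-6-methylphenoxy]-4-methylpent-1-en-3-one F8. Wittig methylenation of this ketone (Ph3P=CH2, THF) should come back to the route at diene 14.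

Step 12. Aryl migration in the peracid adduct of the hindered ketone may be slow, so that oxidation of the electron-rich ring B by the peracid, or acid-promoted loss of the benzyl group, competes. The fallback replaces the ketone oxidation by a reduction and peroxide rearrangement sequence. From ketone 17, NaBH4 in MeOH should give racemic 1-{4-[2-(benzyloxy)-3-isopropyl-5-methoxy-6-methylphenoxy]-5-isopropyl-2-methylphenyl}ethanol F9. Aqueous H2O2 with catalytic p-TsOH should convert it into the racemic benzylic hydroperoxide 2-(benzyloxy)-3-[4-(1-hydroperoxyethyl)-2-isopropyl-5-methylphenoxy]-1-isopropyl-5-methoxy-4-methylbenzene F10. Under the same acid this should undergo Hock rearrangement (aryl migration to oxygen, loss of acetaldehyde) and come back to the route at phenol 19.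

**Further compounds**

F1 | step 10 | 1-{4-[2-(benzyloxy)-3-isopropyl-5-methoxy-6-methylphenoxy]-5-isopropylcyclohexa-1,4-dien-1-yl}ethanone | CC(=O)C1=CCC(Oc2c(C)c(OC)cc(C(C)C)c2OCc2ccccc2)=C(C(C)C)C1
F2 | step 10 | 1-{4-[2-(benzyloxy)-3-isopropyl-5-methoxy-6-methylphenoxy]-3-isopropylphenyl}ethanone | CC(=O)c1ccc(Oc2c(C)c(OC)cc(C(C)C)c2OCc2ccccc2)c(C(C)C)c1
F3 | step 10 | 4-[2-(benzyloxy)-3-isopropyl-5-methoxy-6-methylphenoxy]-3-isopropylphenyl acetate | CC(=O)Oc1ccc(Oc2c(C)c(OC)cc(C(C)C)c2OCc2ccccc2)c(C(C)C)c1
F4 | step 10 | 4-[2-(benzyloxy)-3-isopropyl-5-methoxy-6-methylphenoxy]-3-isopropylphenol | Oc1ccc(Oc2c(C)c(OC)cc(C(C)C)c2OCc2ccccc2)c(C(C)C)c1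
F5 | step 10 | 5-[2-(benzyloxy)-3-isopropyl-5-methoxy-6-methylphenoxy]-2-hydroxy-4-isopropylbenzaldehyde | O=Cc1cc(Oc2c(C)c(OC)cc(C(C)C)c2OCc2ccccc2)c(C(C)C)cc1O
F6 | step 10 | 5-[2-(benzyloxy)-3-isopropyl-5-methoxy-6-methylphenoxy]-4-isopropyl-2-methoxybenzaldehyde | COc1cc(C(C)C)c(Oc2c(C)c(OC)cc(C(C)C)c2OCc2ccccc2)cc1C=O
F7 | step 9 | 1-[2-(benzyloxy)-3-isopropyl-5-methoxy-6-methylphenoxy]-3-methylbutan-2-one | CC(C)C(=O)COc1c(C)c(OC)cc(C(C)C)c1OCc1ccccc1
F8 | step 9 | 2-[2-(benzyloxy)-3-isopropyl-5-methoxy-6-methylphenoxy]-4-methylpent-1-en-3-one | C=C(Oc1c(C)c(OC)cc(C(C)C)c1OCc1ccccc1)C(=O)C(C)C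
F9 | step 12 | racemic 1-{4-[2-(benzyloxy)-3-isopropyl-5-methoxy-6-methylphenoxy]-5-isopropyl-2-methylphenyl}ethanol | CC(O)c1cc(C(C)C)c(Oc2c(C)c(OC)cc(C(C)C)c2OCc2ccccc2)cc1C
F10 | step 12 | racemic 2-(benzyloxy)-3-[4-(1-hydroperoxyethyl)-2-isopropyl-5-methylphenoxy]-1-isopropyl-5-methoxy-4-methylbenzene | CC(OO)c1cc(C(C)C)c(Oc2c(C)c(OC)cc(C(C)C)c2OCc2ccccc2)cc1C
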